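**Retrosynthetic overview**
1. Mycaperoxide H ⇐ diimide saturation of C6=C7 and C11=C12 ⇐ Julia–Kocienski union at C11=C12 of a bicyclic tetrazolyl sulfone and a 1,2-dioxane aldehyde acid.
2. Rings A and B ⇐ one thermal intramolecular Diels–Alder reaction of an axially chiral, γ-tethered 2-methylallenoate with an (E,Z)-diene: allene axis → C9, inside (Z)-methyl plus ester-exo → C8 and C5, spare allene C=C → the C1=C10 alkene.
3. Allenoate ⇐ anti-SN2′ carbonylation of an (R)-propargylic mesylate ⇐ transfer hydrogenation of an ynone ⇐ Takai/Suzuki diene from methyl 4,4-dimethyl-5-oxopentanoate.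
4. 1,2-Dioxane ⇐ 6-exo-tet opening of a cis-β-lactone by a tertiary hydroperoxide (inversion at C16, frees CO2H) ⇐ invertive perhydrolysis of an (R)-2,2-disubstituted epoxide; lactone by ketene–aldehyde cyclocondensation, epoxide from Sharpless epoxidation of methallyl alcohol.
5. Ring order: rings A and B together (step 7); the dioxane in the second branch (step 16); union and saturation last.

Assumption: methyl 4,4-dimethyl-5-oxopentanoate (the isobutyraldehyde/methyl acrylate Michael adduct) is bought; C1–C18 follow terpenoid numbering (decalin C1–C10, linker C11–C12, dioxane carbons C13–C16, α-carbon C17, carboxyl C18); "Sa/Ra" are allene axial descriptors.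

**Route**

Step 1
Reactants: 1 methyl 4,4-dimethyl-5-oxopentanoate
Product: 2 methyl (5E)-6-iodo-4,4-dimethylhex-5-enoate
Conditions: CrCl2 (6 equiv), CHI3 (2 equiv), THF, 0 °C → rt
Reagents that add atoms: iodoform IC(I)I
Why: Takai–Utimoto iodo-olefination, in which the geminal dichromium carbenoid adds to the α-quaternary aldehyde and eliminates to the (E)-vinyl iodide (hindered aldehydes give ≥95:5 E) without touching the ester.

Step 2
Reactants: 2 methyl (5E)-6-iodo-4,4-dimethylhex-5-enoate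
Product: 3 methyl (5E,7Z)-4,4-dimethylnona-5,7-dienoate
Conditions: (Z)-prop-1-en-1-ylboronic acid (1.3 equiv), Pd(PPh3)4 (5 mol %), K3PO4, THF/H2O, 45 °C
Reagents that add atoms: (Z)-prop-1-en-1-ylboronic acid C/C=C\B(O)O
Why: Suzuki–Miyaura coupling retains the geometry of both alkenyl partners, so the (5E,7Z)-diene that later places the C8 methyl "inside" is fixed here.

Step 3
Reactants: 3 methyl (5E,7Z)-4,4-dimethylnona-5,7-dienoate
Product: 5 (8E,10Z)-7,7-dimethyldodeca-8,10-dien-2-yn-4-one, via Weinreb amide 4 (not isolated)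
Conditions: MeNH(OMe)·HCl, iPrMgCl, THF, −20 °C; then 1-propynylmagnesium bromide, 0 °C → rt; aq. NH4Cl
Reagents that add atoms: 1-propynylmagnesium bromide CC#C[Mg]Br; N,O-dimethylhydroxylamine hydrochloride CNOC.Cl (its atoms stay only in 4)
Why: One-pot Weinreb amidation followed by Weinreb ketone synthesis, where the chelated tetrahedral adduct stops the alkynyl Grignard addition at the ynone.

Step 4
Reactants: 5 (8E,10Z)-7,7-dimethyldodeca-8,10-dien-2-yn-4-one
Product: 6 (4R,8E,10Z)-7,7-dimethyldodeca-8,10-dien-2-yn-4-ol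
Conditions: RuCl[(R,R)-TsDPEN](p-cymene) (1 mol %), iPrOH, rt
Reagents that add atoms: none
Why: Noyori asymmetric transfer hydrogenation of an alkynyl ketone, in which the (R,R)-catalyst differentiates alkynyl from alkyl and gives the (R)-carbinol (typically ≥97% ee) that later defines the allene axis.

Step 5
Reactants: 6 (4R,8E,10Z)-7,7-dimethyldodeca-8,10-dien-2-yn-4-ol
Product: 7 (4R,8E,10Z)-7,7-dimethyldodeca-8,10-dien-2-yn-4-yl methanesulfonate
Conditions: MsCl, Et3N, CH2Cl2, −78 °C; used directly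
Reagents that add atoms: methanesulfonyl chloride CS(Cl)(=O)=O
Why: O-sulfonylation of the propargylic alcohol proceeds with retention and installs the leaving group for SN2′ chemistry.

Step 6
Reactants: 7 (4R,8E,10Z)-7,7-dimethyldodeca-8,10-dien-2-yn-4-yl methanesulfonate
Product: 8 methyl (Sa,8E,10Z)-2,7,7-trimethyldodeca-2,3,8,10-tetraenoate
Conditions: Pd(PPh3)4 (5 mol %), CO (1 atm), MeOH/THF, rt
Reagents that add atoms: carbon monoxide [C-]#[O+]; methanol CO
Why: Marshall-type alkoxycarbonylation of a propargylic mesylate, in which zerovalent palladium displaces the mesylate anti-SN2′ and CO inserts with retention, so the (R)-carbinol centre becomes the (Sa)-allene axis.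

Step 7
Reactants: 8 methyl (Sa,8E,10Z)-2,7,7-trimethyldodeca-2,3,8,10-tetraenoate
Product: 9 methyl (1R,2R,4aS)-1,2,5,5-tetramethyl-1,2,4a,5,6,7-hexahydronaphthalene-1-carboxylate
Conditions: PhMe (0.01 M), BHT (cat.), 160 °C, sealed tube
Reagents that add atoms: none
Why: Intramolecular Diels–Alder reaction at the ester-activated α,β-bond of the allenoate closes ring A (tether) and ring B (cycloadduct) together; the tether reaches only the allene face syn to C2, so the axis becomes C9 (R), the inside (Z)-methyl and the preference of the slim ester for the exo site beside it (methyl endo, as with methacrylates) give C8 (R) and C5 (S), and the untouched allene π-bond becomes the C1=C10 alkene.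

Step 8
Reactants: 9 methyl (1R,2R,4aS)-1,2,5,5-tetramethyl-1,2,4a,5,6,7-hexahydronaphthalene-1-carboxylate
Product: 10 [(1R,2R,4aS)-1,2,5,5-tetramethyl-1,2,4a,5,6,7-hexahydronaphthalen-1-yl]methanol
Conditions: LiAlH4, Et2O, 0 °C → reflux
Reagents that add atoms: none
Why: Hydride reduction of the hindered ester to the neopentyl alcohol (the ester carbon is C11) leaves both alkenes and all stereocentres untouched.

Step 9
Reactants: 10 [(1R,2R,4aS)-1,2,5,5-tetramethyl-1,2,4a,5,6,7-hexahydronaphthalen-1-yl]methanol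
Product: 11 1-phenyl-5-({[(1R,2R,4aS)-1,2,5,5-tetramethyl-1,2,4a,5,6,7-hexahydronaphthalen-1-yl]methyl}sulfanyl)-1H-tetrazole
Conditions: 1-phenyl-1H-tetrazole-5-thiol, PPh3, DIAD, THF, 0 → 50 °C
Reagents that add atoms: 1-phenyl-1H-tetrazole-5-thiol Sc1nnnn1-c1ccccc1
Why: Mitsunobu thioetherification, in which the acidic, highly nucleophilic thiol displaces the oxyphosphonium at the primary (neopentyl) carbon without involving a stereocentre.

Step 10
Reactants: 11 1-phenyl-5-({[(1R,2R,4aS)-1,2,5,5-tetramethyl-1,2,4a,5,6,7-hexahydronaphthalen-1-yl]methyl}sulfanyl)-1H-tetrazole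
Product: 12 1-phenyl-5-({[(1R,2R,4aS)-1,2,5,5-tetramethyl-1,2,4a,5,6,7-hexahydronaphthalen-1-yl]methyl}sulfonyl)-1H-tetrazole
Conditions: (NH4)6Mo7O24·4H2O (10 mol %), 30% H2O2, EtOH, 0 °C → rt
Reagents that add atoms: hydrogen peroxide OO
Why: Molybdate-catalysed sulfide-to-sulfone oxidation is selective for sulfur over the isolated, hindered alkenes.

Step 11
Reactants: 13 2-methylprop-2-en-1-ol
Product: 15 [(2R)-2-methyloxiran-2-yl]methyl 4-methylbenzenesulfonate, via epoxy alcohol 14 (not isolated)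
Conditions: Ti(OiPr)4 (5 mol %), L-(+)-DIPT (6 mol %), cumene hydroperoxide, 4 Å MS, CH2Cl2, −20 °C; then P(OMe)3, Et3N, TsCl, DMAP (cat.), −10 °C
Reagents that add atoms: cumene hydroperoxide CC(C)(OO)c1ccccc1; 4-methylbenzenesulfonyl chloride Cc1ccc(cc1)S(Cl)(=O)=O
Why: Sharpless asymmetric epoxidation with the L-tartrate gives (S)-2-methylglycidol, and in situ tosylation traps this water-soluble epoxy alcohol without touching the quaternary centre (only the descriptor changes to R).

Step 12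
Reactants: 15 [(2R)-2-methyloxiran-2-yl]methyl 4-methylbenzenesulfonate
Product: 17 (2R)-2-(but-3-en-1-yl)-2-methyloxirane, via tosyloxy alcohol 16 (not isolated)
Conditions: allylMgBr, CuI (10 mol %), THF, −40 °C; then aq. NaOH, rt
Reagents that add atoms: allylmagnesium bromide C=CC[Mg]Br
Why: Copper-catalysed Grignard opening of the epoxide at its CH2, then intramolecular Williamson closure of the tertiary alkoxide onto CH2OTs, relocates the epoxide without breaking any bond to the stereocentre.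

Step 13
Reactants: 17 (2R)-2-(but-3-en-1-yl)-2-methyloxirane
Product: 19 3-[(2R)-2-methyloxiran-2-yl]propanal, via ozonide 18 (not isolated)
Conditions: O3, CH2Cl2, −78 °C; then PPh3, −78 °C → rt
Reagents that add atoms: ozone [O-][O+]=O
Why: Ozonolysis with reductive work-up cleaves the terminal alkene to the C16 aldehyde while the epoxide is inert.

Step 14
Reactants: 19 3-[(2R)-2-methyloxiran-2-yl]propanal
Product: 20 (3S,4R)-3-methyl-4-{2-[(2R)-2-methyloxiran-2-yl]ethyl}oxetan-2-one
Conditions: EtCOCl, O-trimethylsilylquinidine (10 mol %), LiClO4, iPr2NEt, CH2Cl2/Et2O, −78 °C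
Reagents that add atoms: propanoyl chloride CCC(Cl)=O
Why: Nelson's catalytic asymmetric acyl halide–aldehyde cyclocondensation (Wynberg-type ketene–aldehyde [2+2] through a cinchona ammonium enolate) gives the cis-β-lactone and sets C17 (S) and C16 (R) under catalyst control; the pseudoenantiomeric quinine catalyst would give the antipodal lactone.

Step 15
Reactants: 20 (3S,4R)-3-methyl-4-{2-[(2R)-2-methyloxiran-2-yl]ethyl}oxetan-2-one
Product: 21 (3S,4R)-4-[(3S)-3-hydroperoxy-4-hydroxy-3-methylbutyl]-3-methyloxetan-2-one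
Conditions: anhydrous H2O2 in Et2O (10 equiv), H3PMo12O40 (5 mol %), rt
Reagents that add atoms: hydrogen peroxide OO
Why: Phosphomolybdic-acid-catalysed perhydrolysis of a 2,2-disubstituted epoxide, in which H2O2 attacks the activated epoxide at the tertiary carbon with inversion to set C13 and leaves C12 as a primary alcohol.

Step 16
Reactants: 21 (3S,4R)-4-[(3S)-3-hydroperoxy-4-hydroxy-3-methylbutyl]-3-methyloxetan-2-one
Product: 22 (2S)-2-[(3S,6S)-6-(hydroxymethyl)-6-methyl-1,2-dioxan-3-yl]propanoic acid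
Conditions: KOtBu (1.05 equiv), 18-crown-6, THF, −20 → 0 °C; then aq. HCl to pH 3
Reagents that add atoms: none
Why: Proposed new method: the selectively deprotonated hydroperoxide (more acidic and, through the α-effect, more nucleophilic than the alcohol) attacks the lactone β-carbon C16 in a 6-exo-tet SN2 with inversion, which closes the 1,2-dioxane, converts the cis-lactone into the anti C16/C17 pair and releases the carboxylate, while acyl attack would need an eight-membered ring and the product carboxylate is too weak a base for Kornblum–DeLaMare cleavage; the closest known chemistry is SN2 alkyl–oxygen opening of β-lactones by azide, thiolate and carboxylate nucleophiles and Dussault-type intramolecular alkylation of hydroperoxides by secondary sulfonates.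

Step 17
Reactants: 22 (2S)-2-[(3S,6S)-6-(hydroxymethyl)-6-methyl-1,2-dioxan-3-yl]propanoic acid
Product: 23 (2S)-2-[(3S,6S)-6-formyl-6-methyl-1,2-dioxan-3-yl]propanoic acid
Conditions: Dess–Martin periodinane, CH2Cl2, 0 °C → rt
Reagents that add atoms: none
Why: Dess–Martin oxidation of the primary alcohol gives a non-enolisable aldehyde under neutral conditions that the peroxide and the free acid tolerate.

Step 18
Reactants: 12 1-phenyl-5-({[(1R,2R,4aS)-1,2,5,5-tetramethyl-1,2,4a,5,6,7-hexahydronaphthalen-1-yl]methyl}sulfonyl)-1H-tetrazole; 23 (2S)-2-[(3S,6S)-6-formyl-6-methyl-1,2-dioxan-3-yl]propanoic acid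
Product: 24 (2S)-2-[(3S,6S)-6-methyl-6-{(E)-2-[(1R,2R,4aS)-1,2,5,5-tetramethyl-1,2,4a,5,6,7-hexahydronaphthalen-1-yl]ethenyl}-1,2-dioxan-3-yl]propanoic acid
Conditions: 12 (1.1 equiv), 23 (1.0 equiv), KN(SiMe3)2 (2.2 equiv) added last, DME, −78 °C → rt; aq. NH4Cl
Reagents that add atoms: none
Why: Julia–Kocienski olefination, in which the first equivalent of base forms the carboxylate (blocking E1cB opening of the dioxane), the metalated sulfone adds to the aldehyde, and Smiles rearrangement with loss of SO2 forms the C11=C12 alkene without touching a stereocentre.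

Step 19
Reactants: 24 (2S)-2-[(3S,6S)-6-methyl-6-{(E)-2-[(1R,2R,4aS)-1,2,5,5-tetramethyl-1,2,4a,5,6,7-hexahydronaphthalen-1-yl]ethenyl}-1,2-dioxan-3-yl]propanoic acid
Product: 25 mycaperoxide H, (2S)-2-[(3S,6R)-6-methyl-6-{2-[(1R,2R,4aS)-1,2,5,5-tetramethyl-1,2,3,4,4a,5,6,7-octahydronaphthalen-1-yl]ethyl}-1,2-dioxan-3-yl]propanoic acid
Conditions: KO2CN=NCO2K (large excess, in portions), AcOH, MeOH/CH2Cl2, 0 °C → rt, monitored
Reagents that add atoms: none
Why: Diimide reduction delivers H2 in a concerted syn fashion to the two 1,2-disubstituted alkenes (C6=C7 and C11=C12) but spares the O–O bond and the slower, hindered trisubstituted C1=C10 alkene.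

**Compound list**
1 | methyl 4,4-dimethyl-5-oxopentanoate | COC(=O)CCC(C)(C)C=O | starting material
2 | methyl (5E)-6-iodo-4,4-dimethylhex-5-enoate | COC(=O)CCC(C)(C)/C=C/I | intermediate
3 | methyl (5E,7Z)-4,4-dimethylnona-5,7-dienoate | COC(=O)CCC(C)(C)/C=C/C=C\C | intermediate
4 | (5E,7Z)-N-methoxy-N,4,4-trimethylnona-5,7-dienamide | CON(C)C(=O)CCC(C)(C)/C=C/C=C\C | intermediate (not isolated)
5 | (8E,10Z)-7,7-dimethyldodeca-8,10-dien-2-yn-4-one | CC#CC(=O)CCC(C)(C)/C=C/C=C\C | intermediate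
6 | (4R,8E,10Z)-7,7-dimethyldodeca-8,10-dien-2-yn-4-ol | CC#C[C@H](O)CCC(C)(C)/C=C/C=C\C | intermediate
7 | (4R,8E,10Z)-7,7-dimethyldodeca-8,10-dien-2-yn-4-yl methanesulfonate | CC#C[C@H](OS(C)(=O)=O)CCC(C)(C)/C=C/C=C\C | intermediate
8 | methyl (Sa,8E,10Z)-2,7,7-trimethyldodeca-2,3,8,10-tetraenoate | COC(=O)C(C)=[C@@]=C([H])CCC(C)(C)/C=C/C=C\C | intermediate
9 | methyl (1R,2R,4aS)-1,2,5,5-tetramethyl-1,2,4a,5,6,7-hexahydronaphthalene-1-carboxylate | COC(=O)[C@@]1(C)C2=CCCC(C)(C)[C@@H]2C=C[C@H]1C | intermediate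
10 | [(1R,2R,4aS)-1,2,5,5-tetramethyl-1,2,4a,5,6,7-hexahydronaphthalen-1-yl]methanol | OC[C@@]1(C)C2=CCCC(C)(C)[C@@H]2C=C[C@H]1C | intermediate
11 | 1-phenyl-5-({[(1R,2R,4aS)-1,2,5,5-tetramethyl-1,2,4a,5,6,7-hexahydronaphthalen-1-yl]methyl}sulfanyl)-1H-tetrazole | c1ccccc1-n1nnnc1SC[C@@]1(C)C2=CCCC(C)(C)[C@@H]2C=C[C@H]1C | intermediate
12 | 1-phenyl-5-({[(1R,2R,4aS)-1,2,5,5-tetramethyl-1,2,4a,5,6,7-hexahydronaphthalen-1-yl]methyl}sulfonyl)-1H-tetrazole | O=S(=O)(C[C@@]1(C)C2=CCCC(C)(C)[C@@H]2C=C[C@H]1C)c1nnnn1-c1ccccc1 | intermediate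
13 | 2-methylprop-2-en-1-ol | C=C(C)CO | starting material
14 | [(2S)-2-methyloxiran-2-yl]methanol | OC[C@@]1(C)CO1 | intermediate (not isolated)
15 | [(2R)-2-methyloxiran-2-yl]methyl 4-methylbenzenesulfonate | Cc1ccc(cc1)S(=O)(=O)OC[C@@]1(C)CO1 | intermediate
16 | (2R)-2-hydroxy-2-methylhex-5-en-1-yl 4-methylbenzenesulfonate (present as its bromomagnesium alkoxide) | C=CCC[C@@](C)(O)COS(=O)(=O)c1ccc(C)cc1 | intermediate (not isolated)
17 | (2R)-2-(but-3-en-1-yl)-2-methyloxirane | C=CCC[C@]1(C)CO1 | intermediate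
18 | 3-{2-[(2R)-2-methyloxiran-2-yl]ethyl}-1,2,4-trioxolane | C1(CC[C@]2(C)CO2)OCOO1 | intermediate (not isolated)
19 | 3-[(2R)-2-methyloxiran-2-yl]propanal | O=CCC[C@]1(C)CO1 | intermediate
20 | (3S,4R)-3-methyl-4-{2-[(2R)-2-methyloxiran-2-yl]ethyl}oxetan-2-one | C[C@@H]1C(=O)O[C@@H]1CC[C@]2(C)CO2 | intermediate
21 | (3S,4R)-4-[(3S)-3-hydroperoxy-4-hydroxy-3-methylbutyl]-3-methyloxetan-2-one | C[C@@H]1C(=O)O[C@@H]1CC[C@@](C)(CO)OO | intermediate
22 | (2S)-2-[(3S,6S)-6-(hydroxymethyl)-6-methyl-1,2-dioxan-3-yl]propanoic acid | C[C@H](C(=O)O)[C@@H]1CC[C@@](C)(CO)OO1 | intermediate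
23 | (2S)-2-[(3S,6S)-6-formyl-6-methyl-1,2-dioxan-3-yl]propanoic acid | C[C@H](C(=O)O)[C@@H]1CC[C@@](C)(C=O)OO1 | intermediate
24 | (2S)-2-[(3S,6S)-6-methyl-6-{(E)-2-[(1R,2R,4aS)-1,2,5,5-tetramethyl-1,2,4a,5,6,7-hexahydronaphthalen-1-yl]ethenyl}-1,2-dioxan-3-yl]propanoic acid | C[C@H](C(=O)O)[C@@H]1CC[C@@](C)(/C=C/[C@@]2(C)C3=CCCC(C)(C)[C@@H]3C=C[C@H]2C)OO1 | intermediate
25 | mycaperoxide H | C[C@H](C(=O)O)[C@@H]1CC[C@@](C)(CC[C@@]2(C)C3=CCCC(C)(C)[C@@H]3CC[C@H]2C)OO1 | target

**Totals**
Total step count: 19. Longest linear sequence: 12 (steps 1–10, 18, 19); the dioxane branch is steps 11–17.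

**Three steps most likely to fail**

Step 7. The (Z)-diene is a sluggish diene, the ester-exo/methyl-endo preference is argued by analogy and not demonstrated, and the unactivated allene π-bond could compete through a five-membered tether. The fallback swaps the roles of the two C9 substituents so that the conventional ester-endo transition state gives the right relative configuration; it sets out from 3 and comes back at 10. The Weinreb amide 4 made in the flask from 3 is treated with the lithium acetylide of 1-methoxy-4-[(prop-2-yn-1-yloxy)methyl]benzene to give the PMB-oxy ynone F1. RuCl[(S,S)-TsDPEN](p-cymene) in iPrOH gives the (S)-propargylic alcohol F2, MsCl/Et3N its mesylate F3, and Pd(PPh3)4/CO/MeOH the (Ra)-allenoate F4, whose ester now occupies the site that must become the C9 methyl. Cycloaddition promoted by Me2AlCl (CH2Cl2, −40 °C) or heat, through the ester-endo transition state, gives the bicyclic ester F5. LiAlH4 gives the alcohol F6, MsCl/Et3N the neopentyl mesylate F7, LiBHEt3 reduces this to the C9-methyl PMB ether F8, and DDQ (CH2Cl2/H2O) releases 10.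

Step 16. Opening a β-lactone with a peroxide anion is unprecedented; acyl attack, β-elimination or fragmentation of the β-hydroxy hydroperoxide may compete. The fallback replaces the SN2 closure by the classical peroxy-Michael closure; it sets out from 19 and comes back at 22. Wittig reaction of 19 with Ph3P=C(Me)CO2Me gives the (E)-enoate epoxide F9; the same H3PMo12O40/H2O2 perhydrolysis gives the hydroperoxy enoate F10 with C13 still set by inversion. Et2NH in CF3CH2OH then closes the ring to the dioxane methyl ester F11, which must be separated by chromatography from its C16/C17 diastereomers because these two centres are only substrate-controlled here. LiOH (THF/H2O) gives 22.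

Step 18. Both partners are neopentyl-type (C11 next to quaternary C9, the aldehyde on quaternary C13), so addition of the sulfone anion may be slow. The fallback uses the more nucleophilic phosphorus ylide; it sets out from 10 and comes back at 25. I2/PPh3/imidazole converts 10 into the neopentyl iodide F12, neat PPh3 at 130 °C gives the phosphonium iodide F13, and the ylide from NaN(SiMe3)2 reacts with the sodium carboxylate of 23 to give the (Z)-alkene acid F14 (or an E/Z mixture containing 24). The same diimide reduction (KO2CN=NCO2K, AcOH) gives 25.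

Further compounds
F1 | step 7 | (8E,10Z)-1-[(4-methoxyphenyl)methoxy]-7,7-dimethyldodeca-8,10-dien-2-yn-4-one | COc1ccc(COCC#CC(=O)CCC(C)(C)/C=C/C=C\C)cc1
F2 | step 7 | (4S,8E,10Z)-1-[(4-methoxyphenyl)methoxy]-7,7-dimethyldodeca-8,10-dien-2-yn-4-ol | COc1ccc(COCC#C[C@@H](O)CCC(C)(C)/C=C/C=C\C)cc1
F3 | step 7 | (4S,8E,10Z)-1-[(4-methoxyphenyl)methoxy]-7,7-dimethyldodeca-8,10-dien-2-yn-4-yl methanesulfonate | COc1ccc(COCC#C[C@@H](OS(C)(=O)=O)CCC(C)(C)/C=C/C=C\C)cc1
F4 | step 7 | methyl (Ra,8E,10Z)-2-{[(4-methoxyphenyl)methoxy]methyl}-7,7-dimethyldodeca-2,3,8,10-tetraenoate | COC(=O)C(COCc1ccc(OC)cc1)=[C@]=C([H])CCC(C)(C)/C=C/C=C\C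
F5 | step 7 | methyl (1S,2R,4aS)-1-{[(4-methoxyphenyl)methoxy]methyl}-2,5,5-trimethyl-1,2,4a,5,6,7-hexahydronaphthalene-1-carboxylate | COc1ccc(COC[C@@]2(C(=O)OC)C3=CCCC(C)(C)[C@@H]3C=C[C@H]2C)cc1
F6 | step 7 | [(1R,2R,4aS)-1-{[(4-methoxyphenyl)methoxy]methyl}-2,5,5-trimethyl-1,2,4a,5,6,7-hexahydronaphthalen-1-yl]methanol | COc1ccc(COC[C@@]2(CO)C3=CCCC(C)(C)[C@@H]3C=C[C@H]2C)cc1
F7 | step 7 | [(1S,2R,4aS)-1-{[(4-methoxyphenyl)methoxy]methyl}-2,5,5-trimethyl-1,2,4a,5,6,7-hexahydronaphthalen-1-yl]methyl methanesulfonate | COc1ccc(COC[C@@]2(COS(C)(=O)=O)C3=CCCC(C)(C)[C@@H]3C=C[C@H]2C)cc1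
F8 | step 7 | 1-methoxy-4-({[(1R,2R,4aS)-1,2,5,5-tetramethyl-1,2,4a,5,6,7-hexahydronaphthalen-1-yl]methoxy}methyl)benzene | COc1ccc(COC[C@@]2(C)C3=CCCC(C)(C)[C@@H]3C=C[C@H]2C)cc1
F9 | step 16 | methyl (2E)-2-methyl-5-[(2R)-2-methyloxiran-2-yl]pent-2-enoate | COC(=O)/C(C)=C/CC[C@]1(C)CO1
F10 | step 16 | methyl (2E,6S)-6-hydroperoxy-7-hydroxy-2,6-dimethylhept-2-enoate | COC(=O)/C(C)=C/CC[C@@](C)(CO)OO
F11 | step 16 | methyl (2S)-2-[(3S,6S)-6-(hydroxymethyl)-6-methyl-1,2-dioxan-3-yl]propanoate | COC(=O)[C@@H](C)[C@@H]1CC[C@@](C)(CO)OO1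
F12 | step 18 | (1R,2R,4aS)-1-(iodomethyl)-1,2,5,5-tetramethyl-1,2,4a,5,6,7-hexahydronaphthalene | IC[C@@]1(C)C2=CCCC(C)(C)[C@@H]2C=C[C@H]1C
F13 | step 18 | triphenyl{[(1R,2R,4aS)-1,2,5,5-tetramethyl-1,2,4a,5,6,7-hexahydronaphthalen-1-yl]methyl}phosphonium iodide | c1ccccc1[P+](c1ccccc1)(c1ccccc1)C[C@@]1(C)C2=CCCC(C)(C)[C@@H]2C=C[C@H]1C.[I-]
F14 | step 18 | (2S)-2-[(3S,6S)-6-methyl-6-{(Z)-2-[(1R,2R,4aS)-1,2,5,5-tetramethyl-1,2,4a,5,6,7-hexahydronaphthalen-1-yl]ethenyl}-1,2-dioxan-3-yl]propanoic acid | C[C@H](C(=O)O)[C@@H]1CC[C@@](C)(/C=C\[C@@]2(C)C3=CCCC(C)(C)[C@@H]3C=C[C@H]2C)OO1
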